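**Retrosynthetic overview**
1. Feature: in ring B (B1 = carbon bearing the butanoyl group; B2, B4, B6 = C–O; B3, B5 = carbons bearing the CH2 links to rings A and C) carbon-bearing and oxygen-bearing atoms alternate, so ring B is the head-to-tail sum of three ynol ether units B1–B2, B3–B4 and B5–B6.
2. Target 24 ⇐ cleavage of seven alkyl ethers ⇐ Friedel–Crafts butanoylation of the free CH on rings A and C (23) ⇐ Houben–Hoesch butanoylation of B1 (21) ⇐ tert-butyl ether cleavage of phenol 17.
3. 17 ⇐ two molecules of tert-butyl ynol ether 9 (units B3–B4 and B5–B6) and ethoxyacetylene 10 (unit B1–B2), joined through ketene, cyclobutenone and benzannulation (bonds B4–B5, B6–B1, B2–B3).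
4. 9 ⇐ benzylic electrophile from 2,4,6-trimethoxytoluene (formylation, reduction, chloride) and lithium tert-butoxyacetylide from trichloroethylene and potassium tert-butoxide.
5. Ring order: rings A and C come ready-made in arene 1; a transient four-membered ring forms first in the key step and ring B is closed last in the same flask.

Key step: step 5

Assumption: the unsubstituted ynol ether is used as commercial ethoxyacetylene, because its ethyl group needs a much higher temperature than tert-butyl for the retro-ene reaction and is removed together with the methyl groups in step 9.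

**Step 1**
Reactants: 1 2,4,6-trimethoxytoluene
Product: 2 2,4,6-trimethoxy-3-methylbenzaldehyde
Conditions: POCl3, DMF, 0 °C to rt; then H2O
Reagents that add atoms: N,N-dimethylformamide CN(C)C=O; water O
Why: Vilsmeier–Haack formylation of an activated arene; the two free ring positions of 1 are equivalent and the first formyl group deactivates the ring against a second attack.

**Step 2**
Reactants: 2 2,4,6-trimethoxy-3-methylbenzaldehyde
Product: 3 (2,4,6-trimethoxy-3-methylphenyl)methanol
Conditions: NaBH4, MeOH, 0 °C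
Reagents that add atoms: none
Why: hydride reduction of an aryl aldehyde under non-acidic conditions, which the acid-labile, electron-rich benzylic alcohol should tolerate.

**Step 3**
Reactants: 4 trichloroethylene; 5 potassium tert-butoxide
Product: 6 (E)-1-tert-butoxy-1,2-dichloroethene
Conditions: THF, −50 °C to rt
Reagents that add atoms: none
Why: dehydrochlorination to dichloroacetylene followed by anti addition of tert-butoxide and protonation (the addition–elimination route to 1,2-dichlorovinyl ethers), which should give the E ether.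

**Step 4**
Reactants: 3 (2,4,6-trimethoxy-3-methylphenyl)methanol; 6 (E)-1-tert-butoxy-1,2-dichloroethene
Product: 9 2-(3-tert-butoxyprop-2-yn-1-yl)-1,3,5-trimethoxy-4-methylbenzene, via benzylic chloride 7 (not isolated), via lithium tert-butoxyacetylide 8 (not isolated)
Conditions: 3: n-BuLi, then MsCl, LiCl, THF, −78 to −30 °C; 6: n-BuLi (2 equiv), THF, −78 to −40 °C; solutions combined, DMPU, −78 °C to rt
Reagents that add atoms: none
Why: SN2 alkylation of a lithium alkoxyacetylide (from 6 by loss of HCl and chlorine–lithium exchange) with a benzylic chloride, which is made from the lithium alkoxide through its mesylate under basic conditions and used at once because it ionises readily.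

**Step 5**
Reactants: 9 2-(3-tert-butoxyprop-2-yn-1-yl)-1,3,5-trimethoxy-4-methylbenzene (two equivalents); 10 ethoxyacetylene
Product: 17 3-tert-butoxy-5-ethoxy-2,4-bis[(2,4,6-trimethoxy-3-methylphenyl)methyl]phenol, via aldoketene 11 (not isolated), via cyclobutenone 12 (not isolated), via vinylketene 13 (not isolated), via vinylcyclobutenone 14 (not isolated), via dienylketene 15 (not isolated), via cyclohexadienone 16 (not isolated)
Conditions: 9 alone, toluene (0.5 M), 80 °C until consumed; then 10 (3 equiv), sealed tube, 95 °C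
Reagents that add atoms: none
Why: Proposed new method: near 80 °C one molecule of 9 should lose isobutene in a retro-ene reaction to give aldoketene 11, which a second molecule of 9 traps by polar [2+2] cycloaddition to cyclobutenone 12 (bond B4–B5); near 95 °C 12 should open in a 4π electrocyclic reaction to vinylketene 13, add 10 in a second [2+2] to vinylcyclobutenone 14 (bonds B6–B1 and B2–B3) and open again to dienylketene 15. Ring B then closes by 6π electrocyclisation of 15, which re-joins B5 and B6 in cyclohexadienone 16, and 16 enolises to phenol 17. The closest known reactions are the thermal conversion of 1-alkoxyalkynes into 3-alkoxycyclobutenones and the Danheiser benzannulation of cyclobutenones with alkoxyacetylenes; what is new is their union in one flask with two different ynol ethers. No stereocentre is set, because the racemic centres of 12, 14 and 16 vanish on ring opening and aromatisation. The two-to-one chemoselectivity rests on the thermal gap between the tert-butyl ether, which fragments near 80 °C, and the ethyl ether, which is stable there and is added only when 9 is consumed. The head-to-tail regiochemistry follows in both [2+2] events from bonding of the electrophilic ketene carbonyl carbon to the oxygen-free nucleophilic alkyne carbon.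

**Step 6**
Reactants: 17 3-tert-butoxy-5-ethoxy-2,4-bis[(2,4,6-trimethoxy-3-methylphenyl)methyl]phenol
Product: 18 5-ethoxy-2,4-bis[(2,4,6-trimethoxy-3-methylphenyl)methyl]benzene-1,3-diol
Conditions: TFA (10 vol%), Et3SiH, CH2Cl2, 0 °C
Reagents that add atoms: none
Why: acidolysis of the doubly ortho-substituted aryl tert-butyl ether, with triethylsilane reducing the tert-butyl cation so that it does not alkylate the free ring positions; the methyl and ethyl ethers should be untouched.

**Step 7**
Reactants: 18 5-ethoxy-2,4-bis[(2,4,6-trimethoxy-3-methylphenyl)methyl]benzene-1,3-diol; 19 butanenitrile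
Product: 21 1-[2-ethoxy-4,6-dihydroxy-3,5-bis[(2,4,6-trimethoxy-3-methylphenyl)methyl]phenyl]butan-1-one, via ketimine 20 (not isolated)
Conditions: ZnCl2, HCl (g), Et2O, 0 °C; then H2O, 90 °C
Reagents that add atoms: water O
Why: Houben–Hoesch acylation, which is C-selective on free resorcinols, at B1 (the only open position of ring B, ortho or para to all three of its oxygens), while the fully etherified outer rings should react far more slowly with the nitrile-derived electrophile; the ketimine hydrochloride 20 is hydrolysed in the same operation.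

**Step 8**
Reactants: 21 1-[2-ethoxy-4,6-dihydroxy-3,5-bis[(2,4,6-trimethoxy-3-methylphenyl)methyl]phenyl]butan-1-one; 22 butanoic anhydride (two equivalents)
Product: 23 1-[3,5-bis[(3-butanoyl-2,4,6-trimethoxy-5-methylphenyl)methyl]-2-ethoxy-4,6-dihydroxyphenyl]butan-1-one
Conditions: AlCl3 (excess), CH2Cl2–PhNO2, 0 °C to rt; then cold aq. HCl
Reagents that add atoms: none
Why: Friedel–Crafts acylation by the acylium species from the anhydride and AlCl3 at the single free CH of each outer ring, each flanked by two methoxy groups, while ring B is fully substituted, deactivated by its ketone and holds its phenols as aluminium phenoxides; any O-demethylation next to the new ketones is harmless because step 9 removes every alkyl group.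

**Step 9**
Reactants: 23 1-[3,5-bis[(3-butanoyl-2,4,6-trimethoxy-5-methylphenyl)methyl]-2-ethoxy-4,6-dihydroxyphenyl]butan-1-one
Product: 24 1-[3,5-bis[(3-butanoyl-2,4,6-trihydroxy-5-methylphenyl)methyl]-2,4,6-trihydroxyphenyl]butan-1-one (CNP0296563.0)
Conditions: BBr3 (excess), CH2Cl2, −78 °C to rt; then MeOH, H2O
Reagents that add atoms: none
Why: Lewis acid cleavage of six aryl methyl ethers and one aryl ethyl ether by BBr3, helped by chelation to the neighbouring ketones, under which the aryl ketones and diarylmethane bridges should persist.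

**Compound list**
1 | 2,4,6-trimethoxytoluene | Cc1c(OC)cc(OC)cc1OC | starting material
2 | 2,4,6-trimethoxy-3-methylbenzaldehyde | Cc1c(OC)cc(OC)c(C=O)c1OC | intermediate
3 | (2,4,6-trimethoxy-3-methylphenyl)methanol | Cc1c(OC)cc(OC)c(CO)c1OC | intermediate
4 | trichloroethylene | ClC=C(Cl)Cl | starting material
5 | potassium tert-butoxide | CC(C)(C)[O-].[K+] | starting material
6 | (E)-1-tert-butoxy-1,2-dichloroethene | Cl/C=C(/Cl)OC(C)(C)C | intermediate
7 | 2-(chloromethyl)-1,3,5-trimethoxy-4-methylbenzene | Cc1c(OC)cc(OC)c(CCl)c1OC | intermediate (not isolated)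
8 | lithium tert-butoxyacetylide | [Li]C#COC(C)(C)C | intermediate (not isolated)
9 | 2-(3-tert-butoxyprop-2-yn-1-yl)-1,3,5-trimethoxy-4-methylbenzene | Cc1c(OC)cc(OC)c(CC#COC(C)(C)C)c1OC | intermediate
10 | ethoxyacetylene | C#COCC | starting material
11 | 3-(2,4,6-trimethoxy-3-methylphenyl)prop-1-en-1-one | O=C=CCc1c(OC)cc(OC)c(C)c1OC | intermediate (not isolated)
12 | 3-tert-butoxy-2,4-bis[(2,4,6-trimethoxy-3-methylphenyl)methyl]cyclobut-2-en-1-one (racemic) | O=C1C(Cc2c(OC)cc(OC)c(C)c2OC)=C(OC(C)(C)C)C1Cc3c(OC)cc(OC)c(C)c3OC | intermediate (not isolated)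
13 | (3Z)-3-tert-butoxy-5-(2,4,6-trimethoxy-3-methylphenyl)-2-[(2,4,6-trimethoxy-3-methylphenyl)methyl]penta-1,3-dien-1-one | O=C=C(Cc1c(OC)cc(OC)c(C)c1OC)/C(OC(C)(C)C)=C/Cc2c(OC)cc(OC)c(C)c2OC | intermediate (not isolated)
14 | 4-[(1Z)-1-tert-butoxy-3-(2,4,6-trimethoxy-3-methylphenyl)prop-1-en-1-yl]-3-ethoxy-4-[(2,4,6-trimethoxy-3-methylphenyl)methyl]cyclobut-2-en-1-one (racemic) | O=C1C=C(OCC)C1(Cc2c(OC)cc(OC)c(C)c2OC)/C(OC(C)(C)C)=C/Cc3c(OC)cc(OC)c(C)c3OC | intermediate (not isolated)
15 | (3E,5Z)-5-tert-butoxy-3-ethoxy-7-(2,4,6-trimethoxy-3-methylphenyl)-4-[(2,4,6-trimethoxy-3-methylphenyl)methyl]hepta-1,3,5-trien-1-one | O=C=C/C(OCC)=C(/Cc1c(OC)cc(OC)c(C)c1OC)\C(OC(C)(C)C)=C\Cc2c(OC)cc(OC)c(C)c2OC | intermediate (not isolated)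
16 | 5-tert-butoxy-3-ethoxy-4,6-bis[(2,4,6-trimethoxy-3-methylphenyl)methyl]cyclohexa-2,4-dien-1-one (racemic) | O=C1C=C(OCC)C(Cc2c(OC)cc(OC)c(C)c2OC)=C(OC(C)(C)C)C1Cc3c(OC)cc(OC)c(C)c3OC | intermediate (not isolated)
17 | 3-tert-butoxy-5-ethoxy-2,4-bis[(2,4,6-trimethoxy-3-methylphenyl)methyl]phenol | Cc1c(OC)cc(OC)c(Cc2c(O)cc(OCC)c(Cc3c(OC)cc(OC)c(C)c3OC)c2OC(C)(C)C)c1OC | intermediate
18 | 5-ethoxy-2,4-bis[(2,4,6-trimethoxy-3-methylphenyl)methyl]benzene-1,3-diol | Cc1c(OC)cc(OC)c(Cc2c(O)cc(OCC)c(Cc3c(OC)cc(OC)c(C)c3OC)c2O)c1OC | intermediate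
19 | butanenitrile | CCCC#N | starting material
20 | 1-[2-ethoxy-4,6-dihydroxy-3,5-bis[(2,4,6-trimethoxy-3-methylphenyl)methyl]phenyl]butan-1-imine (formed as its hydrochloride) | CCCC(=N)c1c(O)c(Cc2c(OC)cc(OC)c(C)c2OC)c(O)c(Cc3c(OC)cc(OC)c(C)c3OC)c1OCC | intermediate (not isolated)
21 | 1-[2-ethoxy-4,6-dihydroxy-3,5-bis[(2,4,6-trimethoxy-3-methylphenyl)methyl]phenyl]butan-1-one | CCCC(=O)c1c(O)c(Cc2c(OC)cc(OC)c(C)c2OC)c(O)c(Cc3c(OC)cc(OC)c(C)c3OC)c1OCC | intermediate
22 | butanoic anhydride | CCCC(=O)OC(=O)CCC | starting material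
23 | 1-[3,5-bis[(3-butanoyl-2,4,6-trimethoxy-5-methylphenyl)methyl]-2-ethoxy-4,6-dihydroxyphenyl]butan-1-one | CCCC(=O)c1c(OC)c(C)c(OC)c(Cc2c(O)c(Cc3c(OC)c(C)c(OC)c(C(=O)CCC)c3OC)c(OCC)c(C(=O)CCC)c2O)c1OC | intermediate
24 | 1-[3,5-bis[(3-butanoyl-2,4,6-trihydroxy-5-methylphenyl)methyl]-2,4,6-trihydroxyphenyl]butan-1-one | CCCC(=O)c1c(O)c(C)c(O)c(Cc2c(O)c(Cc3c(O)c(C)c(O)c(C(=O)CCC)c3O)c(O)c(C(=O)CCC)c2O)c1O | target

**Step count:** 9 steps in total; longest linear sequence 8 steps (steps 1, 2, 4, 5, 6, 7, 8, 9).

**Steps most likely to fail**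

1. Step 5 (the new method). Possible failures are loss of isobutene from cyclobutenone 12 before it opens, self-condensation of the ketene as 9 runs out, slow ring opening of the alkoxy-substituted cyclobutenone, and O-acylation of the product phenol by ketenes. Fallback, setting out from 3 and coming back at 24: ring B is taken ready-made. Two equivalents of 3 are added slowly to commercial 1-(2,4,6-trihydroxyphenyl)butan-1-one (CCCC(=O)c1c(O)cc(O)cc1O) with catalytic p-TsOH in MeCN at 0 °C. This Friedel–Crafts benzylation should give 1-[2,4,6-trihydroxy-3,5-bis[(2,4,6-trimethoxy-3-methylphenyl)methyl]phenyl]butan-1-one F1. Butanoic anhydride 22 and AlCl3 as in step 8 should then acylate the two outer rings to 1-[3,5-bis[(3-butanoyl-2,4,6-trimethoxy-5-methylphenyl)methyl]-2,4,6-trihydroxyphenyl]butan-1-one F2, and BBr3 as in step 9 should give 24.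

2. Step 4. The benzylic chloride may ionise and alkylate the free ring position of another molecule before the acetylide reaches it. Fallback, setting out from 2 and coming back at 9: the ring is blocked and deactivated first. NBS in MeCN should brominate the last free ring position of 2 to give 3-bromo-2,4,6-trimethoxy-5-methylbenzaldehyde F3. NaBH4 should reduce it to (3-bromo-2,4,6-trimethoxy-5-methylphenyl)methanol F4, and PBr3 in Et2O should give 1-bromo-3-(bromomethyl)-2,4,6-trimethoxy-5-methylbenzene F5. This bromide should be isolable because the ring is fully substituted, the methoxy groups are twisted out of conjugation and no ring position is left for self-alkylation. It should alkylate 8 to 1-bromo-3-(3-tert-butoxyprop-2-yn-1-yl)-2,4,6-trimethoxy-5-methylbenzene F6. Bromine–lithium exchange with t-BuLi at −78 °C and a MeOH quench should return 9.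

3. Step 8. The strong Lewis acid may cleave or shift the benzylic bridges between the electron-rich rings before the outer rings are acylated, and O-butanoylation of the ring B phenols may compete (brief K2CO3 in MeOH would return the phenols). Fallback, setting out from 21 and coming back at 24: the order is reversed. BBr3 should first give 1-[2,4,6-trihydroxy-3,5-bis[(2,4,6-trihydroxy-3-methylphenyl)methyl]phenyl]butan-1-one F7. A Houben–Hoesch acylation of its two outer rings with butanenitrile 19, ZnCl2 and HCl in Et2O at 0 °C, which is C-selective on phloroglucinols, should give 1-[3,5-bis[(3-butanimidoyl-2,4,6-trihydroxy-5-methylphenyl)methyl]-2,4,6-trihydroxyphenyl]butan-1-one F8 as its bis-hydrochloride. Warm water should hydrolyse it to 24.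

**Further compounds**
F1 | step 5 | 1-[2,4,6-trihydroxy-3,5-bis[(2,4,6-trimethoxy-3-methylphenyl)methyl]phenyl]butan-1-one | CCCC(=O)c1c(O)c(Cc2c(OC)cc(OC)c(C)c2OC)c(O)c(Cc3c(OC)cc(OC)c(C)c3OC)c1O
F2 | step 5 | 1-[3,5-bis[(3-butanoyl-2,4,6-trimethoxy-5-methylphenyl)methyl]-2,4,6-trihydroxyphenyl]butan-1-one | CCCC(=O)c1c(OC)c(C)c(OC)c(Cc2c(O)c(Cc3c(OC)c(C)c(OC)c(C(=O)CCC)c3OC)c(O)c(C(=O)CCC)c2O)c1OC
F3 | step 4 | 3-bromo-2,4,6-trimethoxy-5-methylbenzaldehyde | Cc1c(OC)c(Br)c(OC)c(C=O)c1OC
F4 | step 4 | (3-bromo-2,4,6-trimethoxy-5-methylphenyl)methanol | Cc1c(OC)c(Br)c(OC)c(CO)c1OC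
F5 | step 4 | 1-bromo-3-(bromomethyl)-2,4,6-trimethoxy-5-methylbenzene | Cc1c(OC)c(Br)c(OC)c(CBr)c1OC
F6 | step 4 | 1-bromo-3-(3-tert-butoxyprop-2-yn-1-yl)-2,4,6-trimethoxy-5-methylbenzene | Cc1c(OC)c(Br)c(OC)c(CC#COC(C)(C)C)c1OC
F7 | step 8 | 1-[2,4,6-trihydroxy-3,5-bis[(2,4,6-trihydroxy-3-methylphenyl)methyl]phenyl]butan-1-one | CCCC(=O)c1c(O)c(Cc2c(O)cc(O)c(C)c2O)c(O)c(Cc3c(O)cc(O)c(C)c3O)c1O
F8 | step 8 | 1-[3,5-bis[(3-butanimidoyl-2,4,6-trihydroxy-5-methylphenyl)methyl]-2,4,6-trihydroxyphenyl]butan-1-one | CCCC(=N)c1c(O)c(C)c(O)c(Cc2c(O)c(Cc3c(O)c(C)c(O)c(C(=N)CCC)c3O)c(O)c(C(=O)CCC)c2O)c1O
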